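The cyclopentane is disconnected at the bond between its lone CH2 (C3) and the isopropyl carbinol carbon (C4). The key step is a Rh(II)-carbenoid 1,5 C–H insertion: a diazoacetyl group on the quaternary ring carbon C1 inserts with retention into the silyloxy-activated methine C4–H of a side chain on neighbouring C5, closing the five-membered ring trans-fused on a finished epoxycycloheptane and turning a secondary carbinol into the tetrasubstituted C4. It exploits the C2 oxygen (as diazoketone carbonyl) and the C4 oxygen (as C–H activator), which are 1,3 across the ring. The precursor is a monocyclic trans-1,2-disubstituted cycloheptane oxide built by conjugate addition–aldol on a ring-expanded dienone.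

Key step: step 11

Remark (numbering): daucane numbering is used throughout. C1 = quaternary ring-fusion carbon (CH3), C2 = CH–OAc, C3 = CH2, C4 = C(OH)(i-Pr), C5 = ring-fusion CH, C6 = CH–O-anisoyl, C7 = CH2, C8 = epoxide C(CH3), C9 = epoxide CH, C10 = CH2. The target is (1S,2R,4S,5R,6R,8S,9R).

Remark (assumption): the antipode of the chiral ligand in step 4 is defined by its product, i.e. the one that gives the (S) quaternary carbon of 9.

**Step 1**
Reactants: 1 2,5-dimethylanisole
Product: 2 1-methoxy-2,5-dimethylcyclohexa-1,4-diene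
Conditions: Li, liq. NH3, THF, t-BuOH, −78 to −33 °C
Reagents that add atoms: none
Why: Birch reduction of an alkyl anisole leaves the methoxy and both methyl groups on sp2 carbons, so the 2,5-dihydro product with a tetrasubstituted enol ether and an isolated trisubstituted alkene is the only regioisomer expected, and no stereocentre is formed.

**Step 2**
Reactants: 2 1-methoxy-2,5-dimethylcyclohexa-1,4-diene
Product: 4 2-bromo-3,6-dimethylcyclohepta-2,5-dien-1-one, via dibromocyclopropane 3 (not isolated)
Conditions: CHBr3, KOt-Bu, pentane, −20 °C to rt; then AgNO3, acetone/H2O, rt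
Reagents that add atoms: bromoform BrC(Br)Br; water O
Why: Electrophilic dibromocarbene cyclopropanates the more electron-rich enol ether double bond, and silver-assisted loss of the endo bromide triggers disrotatory cyclopropyl-to-allyl cation opening that the methoxy group pulls through to the ring-expanded α-bromoenone after hydrolysis (dihalocarbene ring expansion of an enol ether), with no stereocentre in the product.

**Step 3**
Reactants: 4 2-bromo-3,6-dimethylcyclohepta-2,5-dien-1-one
Product: 5 3,6-dimethylcyclohepta-2,5-dien-1-one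
Conditions: Pd(PPh3)4 (cat.), Bu3SnH, THF, 0 °C to rt
Reagents that add atoms: none
Why: Palladium-catalysed hydrodehalogenation (oxidative addition into the vinyl C–Br bond, hydride transfer from tin, reductive elimination) removes the bromine under neutral conditions that should keep the skipped C8=C9 alkene out of conjugation.

**Step 4**
Reactants: 5 3,6-dimethylcyclohepta-2,5-dien-1-one; 6 2-bromopropene; 7 isobutyraldehyde
Product: 9 (6S,7S)-7-[(1S)-1-hydroxy-2-methylpropyl]-3,6-dimethyl-6-(prop-1-en-2-yl)cyclohept-3-en-1-one, via aluminium enolate 8 (not isolated)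
Conditions: 6, t-BuLi (2 equiv), Et2O, −78 °C, then Me2AlCl; 5, CuTC (cat.), chiral phosphinamine (SimplePhos-type) ligand (cat.), Et2O, −30 °C; then 7, −78 to −40 °C; aq. Rochelle salt
Reagents that add atoms: none
Why: Copper-catalysed enantioselective conjugate addition of the alkenylalane to the β-methyl enone sets quaternary C1 under ligand control, and the regiodefined aluminium enolate is trapped in an aldol addition with 7 that should enter C5 anti to the bulkier isopropenyl group through a closed Zimmerman–Traxler transition state of the ring (E)-enolate, giving the anti (4S,5S) aldol (tandem asymmetric conjugate addition–aldol).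

**Step 5**
Reactants: 9 anti-aldol ketone
Product: 10 (1R,6S,7R)-7-[(1S)-1-hydroxy-2-methylpropyl]-3,6-dimethyl-6-(prop-1-en-2-yl)cyclohept-3-en-1-ol
Conditions: Et2BOMe, NaBH4, THF/MeOH, −78 °C; AcOH, MeOH azeotrope
Reagents that add atoms: none
Why: In the Narasaka–Prasad reduction the diethylboron chelate of the β-hydroxy ketone is attacked by external hydride axially and anti to H5, which gives the syn-1,3-diol and sets C6 (R) with its oxygen trans to the side chain.

**Step 6**
Reactants: 10 syn-1,3-diol
Product: 11 (1S,3R,4R,5S,7R)-4-[(1S)-1-hydroxy-2-methylpropyl]-1,5-dimethyl-5-(prop-1-en-2-yl)-8-oxabicyclo[5.1.0]octan-3-ol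
Conditions: VO(acac)2 (cat.), t-BuOOH, CH2Cl2, 0 °C
Reagents that add atoms: tert-butyl hydroperoxide CC(C)(C)OO
Why: Vanadium-catalysed hydroxyl-directed epoxidation delivers oxygen to the homoallylic trisubstituted ring alkene on the face of the C6 hydroxyl, setting C8 and C9 syn to O6, while the more remote and less electron-rich isopropenyl group should be left untouched.

**Step 7**
Reactants: 11 epoxy diol; 12 4-methoxybenzoyl chloride
Product: 13 (1S,3R,4S,5S,7R)-4-[(1S)-1-hydroxy-2-methylpropyl]-1,5-dimethyl-5-(prop-1-en-2-yl)-8-oxabicyclo[5.1.0]octan-3-yl 4-methoxybenzoate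
Conditions: pyridine, DMAP (cat.), CH2Cl2, −20 to 0 °C
Reagents that add atoms: none
Why: DMAP-catalysed acylation with the moderately reactive aroyl chloride should select the ring C6 hydroxyl, which has a CH2 neighbour, over the C4 hydroxyl flanked by the isopropyl group and branched C5, and no stereocentre is touched.

**Step 8**
Reactants: 13 C6 mono-anisate
Product: 14 (1S,3R,4R,5S,7R)-1,5-dimethyl-4-[(1S)-2-methyl-1-(triethylsilyloxy)propyl]-5-(prop-1-en-2-yl)-8-oxabicyclo[5.1.0]octan-3-yl 4-methoxybenzoate
Conditions: Et3SiCl, imidazole, DMAP (cat.), DMF, rt to 40 °C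
Reagents that add atoms: chlorotriethylsilane CC[Si](Cl)(CC)CC
Why: Imidazole-promoted silylation of the remaining hindered secondary alcohol avoids the Lewis acidity of silyl triflates toward the epoxide and installs the triethylsilyl ether that later activates C4–H.

**Step 9**
Reactants: 14 triethylsilyl ether
Product: 15 (1S,3R,4R,5S,7R)-5-acetyl-1,5-dimethyl-4-[(1S)-2-methyl-1-(triethylsilyloxy)propyl]-8-oxabicyclo[5.1.0]octan-3-yl 4-methoxybenzoate
Conditions: O3, CH2Cl2, −78 °C; then Me2S
Reagents that add atoms: ozone [O-][O+]=O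
Why: Ozonolysis with reductive work-up cleaves the only remaining alkene, the 1,1-disubstituted isopropenyl group, to the methyl ketone on C1 without touching the epoxide, silyl ether or ester.

**Step 10**
Reactants: 15 methyl ketone
Product: 17 (1S,3R,4R,5S,7R)-5-(2-diazoacetyl)-1,5-dimethyl-4-[(1S)-2-methyl-1-(triethylsilyloxy)propyl]-8-oxabicyclo[5.1.0]octan-3-yl 4-methoxybenzoate, via trifluoroacetyl ketone 16 (not isolated)
Conditions: LiHMDS, THF, −78 °C, CF3CO2CH2CF3; then MsN3, Et3N, H2O, MeCN, rt
Reagents that add atoms: methanesulfonyl azide CS(=O)(=O)N=[N+]=[N-]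
Why: In the Danheiser detrifluoroacetylative diazo transfer the only enolisable position (C3) is trifluoroacetylated via its lithium enolate, and the activated 1,3-diketone takes the diazo group from mesyl azide with loss of the trifluoroacetyl group as the sulfonamide.

**Step 11**
Reactants: 17 α-diazoketone
Product: 18 (1S,4S,5R,6R,8S,9R)-8,9-epoxy-2-oxo-4-(triethylsilyloxy)daucan-6-yl 4-methoxybenzoate
Conditions: Rh2(OAc)4 (1 mol %), CH2Cl2, rt, slow addition of 17
Reagents that add atoms: none
Why: Rh(II) decomposes the diazoketone to an electrophilic carbenoid at C3 that inserts into the C4–H bond through a concerted three-centre transition state, the known intramolecular 1,5 C–H insertion of α-diazoketones to cyclopentanones. The one ring closed is the five-membered ring C1–C2–C3–C4–C5, formed by 1,5-insertion and trans-fused onto the cycloheptane because the diazoacetyl group on C1 and the side chain on C5 are trans. The only new stereocentre, tetrasubstituted C4, is controlled by the stereospecificity of the insertion, which proceeds with retention, so the (4S) carbinol configuration from the aldol is carried over with C3 taking the place of H. The step needs site selectivity, and the substrate secures it: C4–H is a methine activated by the adjacent silyloxy oxygen, whereas C6–H is deactivated by the aroyloxy group and lies on the opposite ring face, and the C1 methyl and C10 hydrogens would give four-membered rings. The alkene was epoxidised beforehand so that cyclopropanation cannot compete, and ylide formation should be slow because the epoxide oxygen is weakly basic and the bulky Et3Si group shields the ether oxygen.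

**Step 12**
Reactants: 18 β-silyloxy ketone
Product: 19 (1S,4S,5R,6R,8S,9R)-8,9-epoxy-4-hydroxy-2-oxodaucan-6-yl 4-methoxybenzoate
Conditions: TBAF, AcOH (1:1), THF, 0 °C to rt
Reagents that add atoms: none
Why: Fluoride cleaves the tertiary Si–O bond, and acetic acid buffering keeps the medium near neutral so that the β-hydroxy ketone should neither undergo retro-aldol cleavage of the new C3–C4 bond nor lose the epoxide.

**Step 13**
Reactants: 19 β-hydroxy ketone
Product: 20 (1S,2R,4S,5R,6R,8S,9R)-8,9-epoxy-2,4-dihydroxydaucan-6-yl 4-methoxybenzoate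
Conditions: Me4NBH(OAc)3, MeCN/AcOH, −30 °C
Reagents that add atoms: none
Why: In the Evans–Saksena reduction the triacetoxyborohydride binds to the C4 hydroxyl and delivers hydride intramolecularly to the C2 ketone from the face of O4, giving the 1,3-anti (trans) diol and thus (2R).

**Step 14**
Reactants: 20 diol
Product: 21 (1S,2R,4S,5R,6R,8S,9R)-2-acetoxy-8,9-epoxy-4-hydroxydaucan-6-yl 4-methoxybenzoate (CNP0317703.1)
Conditions: Ac2O, pyridine, DMAP (cat.), CH2Cl2, 0 °C to rt
Reagents that add atoms: acetic anhydride CC(=O)OC(C)=O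
Why: DMAP-catalysed acetylation esterifies the secondary C2 hydroxyl, while the hindered tertiary C4 hydroxyl does not react under these conditions.

**Compound list**
1 | 2,5-dimethylanisole | COc1cc(C)ccc1C | starting material
2 | 1-methoxy-2,5-dimethylcyclohexa-1,4-diene | COC1=C(C)CC=C(C)C1 | intermediate
3 | 7,7-dibromo-1-methoxy-3,6-dimethylbicyclo[4.1.0]hept-3-ene (racemic, formed in the flask) | COC12CC(C)=CCC1(C)C2(Br)Br | intermediate
4 | 2-bromo-3,6-dimethylcyclohepta-2,5-dien-1-one | O=C1CC(C)=CCC(C)=C1Br | intermediate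
5 | 3,6-dimethylcyclohepta-2,5-dien-1-one | O=C1CC(C)=CCC(C)=C1 | intermediate
6 | 2-bromopropene | CC(Br)=C | starting material
7 | isobutyraldehyde | CC(C)C=O | starting material
8 | dimethylaluminium (S)-3,6-dimethyl-3-(prop-1-en-2-yl)cyclohepta-1,5-dien-1-olate (formed in the flask) | C[Al](C)OC1=C[C@@](C)(C(C)=C)CC=C(C)C1 | intermediate
9 | (6S,7S)-7-[(1S)-1-hydroxy-2-methylpropyl]-3,6-dimethyl-6-(prop-1-en-2-yl)cyclohept-3-en-1-one | O=C1CC(C)=CC[C@](C)(C(C)=C)[C@H]1[C@@H](O)C(C)C | intermediate
10 | (1R,6S,7R)-7-[(1S)-1-hydroxy-2-methylpropyl]-3,6-dimethyl-6-(prop-1-en-2-yl)cyclohept-3-en-1-ol | O[C@@H]1CC(C)=CC[C@](C)(C(C)=C)[C@H]1[C@@H](O)C(C)C | intermediate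
11 | (1S,3R,4R,5S,7R)-4-[(1S)-1-hydroxy-2-methylpropyl]-1,5-dimethyl-5-(prop-1-en-2-yl)-8-oxabicyclo[5.1.0]octan-3-ol | O[C@@H]1C[C@]2(C)O[C@@H]2C[C@](C)(C(C)=C)[C@H]1[C@@H](O)C(C)C | intermediate
12 | 4-methoxybenzoyl chloride | COc1ccc(C(Cl)=O)cc1 | starting material
13 | (1S,3R,4S,5S,7R)-4-[(1S)-1-hydroxy-2-methylpropyl]-1,5-dimethyl-5-(prop-1-en-2-yl)-8-oxabicyclo[5.1.0]octan-3-yl 4-methoxybenzoate | COc1ccc(C(=O)O[C@@H]2C[C@]3(C)O[C@@H]3C[C@](C)(C(C)=C)[C@H]2[C@@H](O)C(C)C)cc1 | intermediate
14 | (1S,3R,4R,5S,7R)-1,5-dimethyl-4-[(1S)-2-methyl-1-(triethylsilyloxy)propyl]-5-(prop-1-en-2-yl)-8-oxabicyclo[5.1.0]octan-3-yl 4-methoxybenzoate | COc1ccc(C(=O)O[C@@H]2C[C@]3(C)O[C@@H]3C[C@](C)(C(C)=C)[C@H]2[C@@H](O[Si](CC)(CC)CC)C(C)C)cc1 | intermediate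
15 | (1S,3R,4R,5S,7R)-5-acetyl-1,5-dimethyl-4-[(1S)-2-methyl-1-(triethylsilyloxy)propyl]-8-oxabicyclo[5.1.0]octan-3-yl 4-methoxybenzoate | COc1ccc(C(=O)O[C@@H]2C[C@]3(C)O[C@@H]3C[C@](C)(C(C)=O)[C@H]2[C@@H](O[Si](CC)(CC)CC)C(C)C)cc1 | intermediate
16 | 4,4,4-trifluoro-1,3-dioxobutyl analogue of 15 (trifluoroacetylated at C3, formed in the flask) | COc1ccc(C(=O)O[C@@H]2C[C@]3(C)O[C@@H]3C[C@](C)(C(=O)CC(=O)C(F)(F)F)[C@H]2[C@@H](O[Si](CC)(CC)CC)C(C)C)cc1 | intermediate
17 | (1S,3R,4R,5S,7R)-5-(2-diazoacetyl)-1,5-dimethyl-4-[(1S)-2-methyl-1-(triethylsilyloxy)propyl]-8-oxabicyclo[5.1.0]octan-3-yl 4-methoxybenzoate | COc1ccc(C(=O)O[C@@H]2C[C@]3(C)O[C@@H]3C[C@](C)(C(=O)C=[N+]=[N-])[C@H]2[C@@H](O[Si](CC)(CC)CC)C(C)C)cc1 | intermediate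
18 | (1S,4S,5R,6R,8S,9R)-8,9-epoxy-2-oxo-4-(triethylsilyloxy)daucan-6-yl 4-methoxybenzoate | COc1ccc(C(=O)O[C@@H]2C[C@]3(C)O[C@@H]3C[C@]3(C)C(=O)C[C@](O[Si](CC)(CC)CC)(C(C)C)[C@@H]23)cc1 | intermediate
19 | (1S,4S,5R,6R,8S,9R)-8,9-epoxy-4-hydroxy-2-oxodaucan-6-yl 4-methoxybenzoate | COc1ccc(C(=O)O[C@@H]2C[C@]3(C)O[C@@H]3C[C@]3(C)C(=O)C[C@](O)(C(C)C)[C@@H]23)cc1 | intermediate
20 | (1S,2R,4S,5R,6R,8S,9R)-8,9-epoxy-2,4-dihydroxydaucan-6-yl 4-methoxybenzoate | COc1ccc(C(=O)O[C@@H]2C[C@]3(C)O[C@@H]3C[C@]3(C)[C@H](O)C[C@](O)(C(C)C)[C@@H]23)cc1 | intermediate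
21 | (1S,2R,4S,5R,6R,8S,9R)-2-acetoxy-8,9-epoxy-4-hydroxydaucan-6-yl 4-methoxybenzoate (CNP0317703.1) | COc1ccc(C(=O)O[C@@H]2C[C@]3(C)O[C@@H]3C[C@]3(C)[C@H](OC(C)=O)C[C@](O)(C(C)C)[C@@H]23)cc1 | target

**Step count and risks**
Total step count: 14. Longest linear sequence: 14 steps (from 1).

Steps most likely to fail:

Step 11 (key step). The carbenoid may be diverted into oxonium-ylide formation at the epoxide oxygen, or hydride abstraction at C4 may be followed by silyl transfer instead of C–C bond formation. The fallback closes the same C3–C4 bond by an intramolecular aldol addition. It sets out from 13: Dess–Martin oxidation of the free C4 hydroxyl should give isopropyl ketone F1, and ozonolysis of the isopropenyl group then gives 1,4-diketone F2. Kinetic deprotonation of the methyl ketone (LiHMDS, THF, −78 °C, cold acetic acid quench) lets the C3 enolate add to the C4 ketone in a 5-(enolexo)-exo-trig closure, in which the isopropyl group should settle anti to C6. This gives β-hydroxy ketone 19, where the route is rejoined.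

Step 4. Aldol trapping of the aluminium enolate may be sluggish, anti selectivity may erode, or facial selectivity at C5 may be poor. The fallback separates enolate formation from the aldol and changes the enolate metal. It sets out from 5: the same conjugate addition is quenched with Me3SiCl/Et3N to give silyl enol ether F3, which is transmetallated with Bu2BOTf to boron enolate F4. Its aldol addition to 7 through a tight closed transition state, followed by non-oxidative work-up, comes back to 9.

Step 3. Hydrodebromination may be accompanied by conjugate reduction of the enone or by migration of the skipped double bond into conjugation. The fallback avoids the bromide altogether. It sets out from 2: the chlorocarbenoid from CH2Cl2 and MeLi should give mainly the endo-chloro adduct, chlorocyclopropane F5, whose silver-assisted ring expansion (AgNO3, aqueous acetone) gives the halogen-free dienone and so comes back to 5.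

**Further compounds**
F1 | step 11 | C4 ketone of 13 (isobutyryl group on C5) | COc1ccc(C(=O)O[C@@H]2C[C@]3(C)O[C@@H]3C[C@](C)(C(C)=C)[C@H]2C(=O)C(C)C)cc1
F2 | step 11 | 1,4-diketone (acetyl on C1, isobutyryl on C5) | COc1ccc(C(=O)O[C@@H]2C[C@]3(C)O[C@@H]3C[C@](C)(C(C)=O)[C@H]2C(=O)C(C)C)cc1
F3 | step 4 | (S)-trimethyl{[3,6-dimethyl-3-(prop-1-en-2-yl)cyclohepta-1,5-dien-1-yl]oxy}silane | C[Si](C)(C)OC1=C[C@@](C)(C(C)=C)CC=C(C)C1
F4 | step 4 | dibutylboron enolate corresponding to F3 | CCCCB(CCCC)OC1=C[C@@](C)(C(C)=C)CC=C(C)C1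
F5 | step 3 | 7-chloro-1-methoxy-3,6-dimethylbicyclo[4.1.0]hept-3-ene (racemic, endo chloride) | COC12CC(C)=CCC1(C)C2Cl
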